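**Plan**
Numbering: ring A is C1(O-acyl)–C2(OH)–C3–C4–C9(CH3)–C10(CH3); ring B is C4=C5–C6(=O)–C7(OH)=C8–C9; β is the face of the C9 methyl.
Retrosynthesis: cut the C1–O ester bond (acid from (S)-2-methylbutan-1-ol); take the C7 enol and C4=C5 back to a C5=C6 silyl enol ether, the C10 methyl back to a C10 ketone, and remove the C1 and C2 oxygens; then cut C4–C9 and C7–C8.
The cut is possible because quaternary C9 (bearing CH3, C8, C10, C4) is the α-carbon of an isopropenyl ketone once C10 is a carbonyl, and ring B is a cyclohexene whose C6 oxygen is the silyloxy group of a diene C4=C5–C6=C7.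
Forward: an acyclic trienone closes rings A and B together in an intramolecular Diels–Alder reaction. Ring A is then built up from the C10 ketone while ring B stays masked: C1=C2 desaturation, C2 oxygenation by conjugate borylation, C1 hydroxylation, C10 methylenation. Unmasking the enone, hydrogenation, esterification and C7 oxidation finish the route.
Stereochemistry: C9 from the chiral oxazaborolidinium catalyst; C2 from the chiral copper–boryl catalyst; C1 anti to the C2 silyloxy group; C10 by hydrogen delivery opposite the C9 methyl; the side-chain centre from (S)-2-methylbutan-1-ol.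

Key step: step 5

The catalyst antipodes in steps 5 and 7 are chosen by trial to give (S)-C9 and the C2 α-boronate; each sense is checked on first use (step 5 by Pd(OAc)2 oxidation of a sample of the adduct to the known Wieland–Miescher ketone).

**Route**

Step 1
Reactants: 1 hex-5-enoic acid
Product: 2 N-methoxy-N-methylhex-5-enamide
Conditions: MeNH(OMe)·HCl, EDC·HCl, N-methylmorpholine, CH2Cl2, 0 °C to rt
Reagents that add atoms: N,O-dimethylhydroxylamine hydrochloride, CNOC.Cl
Why: Carbodiimide amide coupling should give the Weinreb amide, which holds the future C10 at the acyl level and is inert to the enolisation of step 3.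

Step 2
Reactants: 2 N-methoxy-N-methylhex-5-enamide; 3 methyl vinyl ketone
Product: 4 (E)-N-methoxy-N-methyl-7-oxooct-5-enamide
Conditions: 3 (3 equiv), second-generation Hoveyda–Grubbs catalyst RuCl2(=CH-C6H4-2-O-i-Pr)(H2IMes) (3 mol%), CH2Cl2, 40 °C
Reagents that add atoms: none
Why: Olefin cross-metathesis between a terminal alkene and an electron-poor vinyl ketone favours the cross product and should give the E-enone (C4=C5, C6=O in target numbering).

Step 3
Reactants: 4 (E)-N-methoxy-N-methyl-7-oxooct-5-enamide
Product: 5 (E)-7-(tert-butyldimethylsilyloxy)-N-methoxy-N-methylocta-5,7-dienamide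
Conditions: TBSOTf, Et3N, CH2Cl2, −78 to 0 °C
Reagents that add atoms: tert-butyldimethylsilyl trifluoromethanesulfonate, CC(C)(C)[Si](C)(C)OS(=O)(=O)C(F)(F)F
Why: Silyl enol ether formation by soft enolisation removes a methyl proton of the enone and should give the 2-silyloxy-1,3-diene, the amide not being enolised under these conditions.

Step 4
Reactants: 5 (E)-7-(tert-butyldimethylsilyloxy)-N-methoxy-N-methylocta-5,7-dienamide; 6 isopropenylmagnesium bromide
Product: 8 (E)-9-(tert-butyldimethylsilyloxy)-2-methyldeca-1,7,9-trien-3-one, via bromomagnesium hemiaminal 7 (not isolated)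
Conditions: 6 (1.3 equiv), THF, −20 to 0 °C; poured into cold aq NH4Cl; product kept below 0 °C and used at once
Reagents that add atoms: none
Why: Weinreb ketone synthesis: the chelated tetrahedral adduct resists a second addition and should collapse on buffered quench to the isopropenyl ketone, the silyl dienol ether tolerating the Grignard reagent and the mild work-up.

Step 5
Reactants: 8 (E)-9-(tert-butyldimethylsilyloxy)-2-methyldeca-1,7,9-trien-3-one
Product: 9 (4aR,8aS)-6-(tert-butyldimethylsilyloxy)-8a-methyl-3,4,4a,7,8,8a-hexahydronaphthalen-1(2H)-one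
Conditions: 1-(o-tolyl)-3,3-diphenyltetrahydro-1H,3H-pyrrolo[1,2-c][1,3,2]oxazaborole·HNTf2 (20 mol%, the antipode that furnishes (S)-C9), CH2Cl2, −78 to −40 °C
Reagents that add atoms: none
Why: Proposed new method: the N-protonated oxazaborolidine binds the C10 carbonyl of the isopropenyl ketone, lowers the enone LUMO and shields one face of C8=C9, and the tethered 2-silyloxydiene adds in a concerted, asynchronous [4+2] in which C7–C8 bonding leads and C4–C9 bonding follows. The closest known reactions are Lewis-acid-promoted intramolecular Diels–Alder cyclisations of 1,7,9-decatrien-3-ones and oxazaborolidinium-catalysed intermolecular additions of 2-silyloxydienes to α-substituted enones; their union in one enantioselective intramolecular reaction is the untested part. Ring B is the cyclohexene made directly by the cycloaddition (six-membered, both new bonds), and ring A closes at the same time as a six-membered ring through C4–C9 with the C10–C1–C2–C3 chain inside the bicycle (fused, type 1 mode with the carbonyl in the tether). The quaternary centre C9 is set by the catalyst through its choice of enone face, while C4 follows from the endo placement of the tether carbonyl, which gives the cis ring fusion and is erased in step 11. The step needs enantioface selectivity and a single regiochemistry: the three-atom C1–C3 link allows only the fused mode, and this matches the diene polarisation (the silyloxy group makes C7 the nucleophilic terminus, which bonds to the enone β-carbon C8). Competing uncatalysed cyclisation is held back by making 8 cold and running the reaction at −78 to −40 °C.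

Step 6
Reactants: 9 (4aR,8aS)-6-(tert-butyldimethylsilyloxy)-8a-methyl-3,4,4a,7,8,8a-hexahydronaphthalen-1(2H)-one
Product: 11 (4aR,8aS)-6-(tert-butyldimethylsilyloxy)-8a-methyl-4a,7,8,8a-tetrahydronaphthalen-1(4H)-one, via lithium enolate 10 (not isolated)
Conditions: LDA, THF, −78 °C; then PhS(Cl)=N-t-Bu, −78 °C
Reagents that add atoms: none
Why: Because C9 is quaternary only C1 can be enolised, so Mukaiyama dehydrogenation (enolate sulfinimidoylation and syn-elimination) should give the C1=C2 enone without touching the silyl enol ether.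

Step 7
Reactants: 11 (4aR,8aS)-6-(tert-butyldimethylsilyloxy)-8a-methyl-4a,7,8,8a-tetrahydronaphthalen-1(4H)-one
Product: 13 (3R,4aR,8aS)-6-(tert-butyldimethylsilyloxy)-3-hydroxy-8a-methyl-3,4,4a,7,8,8a-hexahydronaphthalen-1(2H)-one, via C2 α-pinacolboronate 12 (not isolated)
Conditions: B2pin2, CuCl (5 mol%), NaOt-Bu (10 mol%), 1-[2-(diphenylphosphino)ferrocenyl]ethyldicyclohexylphosphine (Josiphos, 6 mol%, using the enantiomer that gives the C2 α-boronate), MeOH (2 equiv), THF, rt; then NaBO3·4H2O, THF/H2O, rt
Reagents that add atoms: sodium perborate, [Na+].[Na+].O[B-]1(O)OO[B-](O)(O)OO1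
Why: Copper-catalysed conjugate borylation of the cyclic enone places boron on C2 from the α face under control of the chiral bisphosphine, and stereoretentive C–B oxidation should give the C2 α-alcohol (new stereocentre C2 set by the catalyst).

Step 8
Reactants: 13 (3R,4aR,8aS)-6-(tert-butyldimethylsilyloxy)-3-hydroxy-8a-methyl-3,4,4a,7,8,8a-hexahydronaphthalen-1(2H)-one
Product: 14 (3R,4aR,8aS)-3,6-bis(tert-butyldimethylsilyloxy)-8a-methyl-3,4,4a,7,8,8a-hexahydronaphthalen-1(2H)-one
Conditions: TBSCl, imidazole, DMF, rt
Reagents that add atoms: tert-butyldimethylsilyl chloride, CC(C)(C)[Si](C)(C)Cl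
Why: Silylation of the secondary alcohol closes off elimination of the β-hydroxy ketone and provides the bulky C2 group that steers step 9.

Step 9
Reactants: 14 (3R,4aR,8aS)-3,6-bis(tert-butyldimethylsilyloxy)-8a-methyl-3,4,4a,7,8,8a-hexahydronaphthalen-1(2H)-one
Product: 16 (2S,3R,4aR,8aS)-3,6-bis(tert-butyldimethylsilyloxy)-2-hydroxy-8a-methyl-3,4,4a,7,8,8a-hexahydronaphthalen-1(2H)-one, via potassium enolate 15 (not isolated)
Conditions: KHMDS, THF, −78 °C; then 3-phenyl-2-(phenylsulfonyl)oxaziridine, −78 °C; aq NH4Cl at −78 °C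
Reagents that add atoms: 3-phenyl-2-(phenylsulfonyl)oxaziridine, O=S(=O)(c1ccccc1)N1OC1c1ccccc1
Why: Enolate hydroxylation with a sulfonyloxaziridine at C1, the only enolisable carbon, should occur anti to the adjacent C2 silyloxy group and give the C1 β-alcohol (new stereocentre C1 set by 1,2-induction from C2).

Step 10
Reactants: 16 (2S,3R,4aR,8aS)-3,6-bis(tert-butyldimethylsilyloxy)-2-hydroxy-8a-methyl-3,4,4a,7,8,8a-hexahydronaphthalen-1(2H)-one
Product: 17 C10-methylidene allylic alcohol (C1 β-OH; C2 α-OTBS; C5=C6 silyl enol ether; cis-fused)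
Conditions: Cp2Ti(μ-CH2)(μ-Cl)AlMe2 (3 equiv), pyridine, THF, −40 to 0 °C; aq NaOH
Reagents that add atoms: Tebbe reagent (open form; Cl→Al bridge not drawn), C[Al](C)C[Ti](Cl)(C1C=CC=C1)C1C=CC=C1
Why: Tebbe methylenation is non-basic and works on hindered, enolisable ketones, so it should convert the C10 carbonyl into the exocyclic methylene without epimerising C1 or moving the silyl group (one equivalent is consumed by the free hydroxyl).

Step 11
Reactants: 17 C10-methylidene allylic alcohol
Product: 18 C10-methylidene enone (C4=C5, C6=O; C1 β-OH; C2 α-OTBS)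
Conditions: Pd(OAc)2 (1.2 equiv), MeCN/DMSO, 40 °C
Reagents that add atoms: none
Why: Saegusa–Ito oxidation of the silyl enol ether (palladation at C5, β-hydride loss from C4) should give the C4=C5 enone at the position fixed by the cycloaddition.

Step 12
Reactants: 18 C10-methylidene enone
Product: 19 C10 β-methyl enone alcohol (C1 β-OH; C2 α-OTBS)
Conditions: H2 (1 atm), RhCl(PPh3)3 (10 mol%), benzene, rt
Reagents that add atoms: none
Why: Homogeneous rhodium-catalysed hydrogenation reduces the 1,1-disubstituted alkene and not the conjugated trisubstituted one, and hydrogen should add to the α face, away from the β-oriented C9 methyl and C1 hydroxyl that flank the methylene, leaving the C10 methyl β (new stereocentre C10 set by the substrate).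

Step 13
Reactants: 20 (S)-2-methylbutan-1-ol
Product: 22 ethyl (2E,4E,6S)-6-methylocta-2,4-dienoate, via (S)-2-methylbutanal 21 (not isolated)
Conditions: NaOCl, TEMPO (1 mol%), KBr (10 mol%), aq NaHCO3, CH2Cl2, 0 °C; dried CH2Cl2 solution added to (EtO)2P(O)CH2CH=CHCO2Et/LiHMDS, THF, −78 to 0 °C; aq NH4Cl
Reagents that add atoms: triethyl 4-phosphonocrotonate, CCOC(=O)/C=C/CP(=O)(OCC)OCC
Why: Nitroxyl-catalysed hypochlorite oxidation gives the α-branched aldehyde without racemisation, and the vinylogous Horner–Wadsworth–Emmons reaction at low temperature should give the (2E,4E)-dienoate with the (S)-centre intact.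

Step 14
Reactants: 22 ethyl (2E,4E,6S)-6-methylocta-2,4-dienoate
Product: 23 (2E,4E,6S)-6-methylocta-2,4-dienoic acid
Conditions: LiOH, THF/MeOH/H2O, rt; then aq HCl to pH 3
Reagents that add atoms: lithium hydroxide, [Li+].[OH-]
Why: Ester saponification should free the acid, the remote C6 centre and the diene geometry being untouched by aqueous hydroxide at room temperature.

Step 15
Reactants: 19 C10 β-methyl enone alcohol; 23 (2E,4E,6S)-6-methylocta-2,4-dienoic acid
Product: 25 C1 dienoate ester (C2 α-OTBS; C4=C5–C6=O enone), via mixed anhydride 24 (not isolated)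
Conditions: 2,4,6-Cl3C6H2COCl, Et3N, THF, rt; then 19, DMAP, toluene, rt to 60 °C
Reagents that add atoms: none
Why: Yamaguchi esterification through the aroyl mixed anhydride and the acylpyridinium ion is the standard method for crowded secondary alcohols and should acylate C1–OH, the only free hydroxyl, with retention.

Step 16
Reactants: 25 C1 dienoate ester
Product: 27 C7-hydroxy enone (either C7 epimer), via lithium dienolate 26 (not isolated)
Conditions: LiHMDS (1.1 equiv), THF, −78 °C; then 3-phenyl-2-(phenylsulfonyl)oxaziridine, −78 °C; aq NH4Cl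
Reagents that add atoms: 3-phenyl-2-(phenylsulfonyl)oxaziridine, O=S(=O)(c1ccccc1)N1OC1c1ccccc1
Why: Kinetic deprotonation of the enone at C7 gives the cross-conjugated dienolate, and its sulfonyloxaziridine hydroxylation should give the C7 alcohol; its configuration is irrelevant because C7 becomes sp2 in step 17.

Step 17
Reactants: 27 C7-hydroxy enone
Product: 29 C2-O-TBS septeremophilane G, via C6,C7-dione 28 (not isolated)
Conditions: Dess–Martin periodinane (1,1,1-triacetoxy-1,1-dihydro-1,2-benziodoxol-3(1H)-one), CH2Cl2, 0 °C to rt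
Reagents that add atoms: none
Why: Periodinane oxidation of the acyloin gives the 1,2-dione, which should enolise at once toward C8 to the cross-conjugated diosphenol because C9 is quaternary.

Step 18
Reactants: 29 C2-O-TBS septeremophilane G
Product: 30 septeremophilane G
Conditions: HF·pyridine, pyridine, THF, 0 °C to rt
Reagents that add atoms: none
Why: Silyl ether cleavage with buffered hydrogen fluoride should free C2–OH under mildly acidic conditions that avoid acyl migration from C1 and leave the dienone and dienoate alone.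

**Compound list**
1 | hex-5-enoic acid | C=CCCCC(=O)O | starting material
2 | N-methoxy-N-methylhex-5-enamide | C=CCCCC(=O)N(C)OC | intermediate
3 | methyl vinyl ketone | CC(=O)C=C | starting material
4 | (E)-N-methoxy-N-methyl-7-oxooct-5-enamide | CC(=O)/C=C/CCCC(=O)N(C)OC | intermediate
5 | (E)-7-(tert-butyldimethylsilyloxy)-N-methoxy-N-methylocta-5,7-dienamide | C=C(O[Si](C)(C)C(C)(C)C)/C=C/CCCC(=O)N(C)OC | intermediate
6 | isopropenylmagnesium bromide | C=C(C)[Mg]Br | starting material
7 | bromomagnesium hemiaminal from 5 and 6 (not isolated) | C=C(C)C(O[Mg]Br)(CCC/C=C/C(=C)O[Si](C)(C)C(C)(C)C)N(C)OC | intermediate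
8 | (E)-9-(tert-butyldimethylsilyloxy)-2-methyldeca-1,7,9-trien-3-one | C=C(C)C(=O)CCC/C=C/C(=C)O[Si](C)(C)C(C)(C)C | intermediate
9 | (4aR,8aS)-6-(tert-butyldimethylsilyloxy)-8a-methyl-3,4,4a,7,8,8a-hexahydronaphthalen-1(2H)-one | O=C1CCC[C@@H]2C=C(O[Si](C)(C)C(C)(C)C)CC[C@]12C | intermediate
10 | lithium enolate of 9 (not isolated) | [Li]OC1=CCC[C@@H]2C=C(O[Si](C)(C)C(C)(C)C)CC[C@]12C | intermediate
11 | (4aR,8aS)-6-(tert-butyldimethylsilyloxy)-8a-methyl-4a,7,8,8a-tetrahydronaphthalen-1(4H)-one | O=C1C=CC[C@@H]2C=C(O[Si](C)(C)C(C)(C)C)CC[C@]12C | intermediate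
12 | C2 α-pinacolboronate of the C10 ketone (not isolated) | O=C1C[C@H](B3OC(C)(C)C(C)(C)O3)C[C@@H]2C=C(O[Si](C)(C)C(C)(C)C)CC[C@]12C | intermediate
13 | (3R,4aR,8aS)-6-(tert-butyldimethylsilyloxy)-3-hydroxy-8a-methyl-3,4,4a,7,8,8a-hexahydronaphthalen-1(2H)-one | O=C1C[C@H](O)C[C@@H]2C=C(O[Si](C)(C)C(C)(C)C)CC[C@]12C | intermediate
14 | (3R,4aR,8aS)-3,6-bis(tert-butyldimethylsilyloxy)-8a-methyl-3,4,4a,7,8,8a-hexahydronaphthalen-1(2H)-one | O=C1C[C@H](O[Si](C)(C)C(C)(C)C)C[C@@H]2C=C(O[Si](C)(C)C(C)(C)C)CC[C@]12C | intermediate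
15 | potassium enolate of 14 (not isolated) | [K]OC1=C[C@H](O[Si](C)(C)C(C)(C)C)C[C@@H]2C=C(O[Si](C)(C)C(C)(C)C)CC[C@]12C | intermediate
16 | (2S,3R,4aR,8aS)-3,6-bis(tert-butyldimethylsilyloxy)-2-hydroxy-8a-methyl-3,4,4a,7,8,8a-hexahydronaphthalen-1(2H)-one | O=C1[C@@H](O)[C@H](O[Si](C)(C)C(C)(C)C)C[C@@H]2C=C(O[Si](C)(C)C(C)(C)C)CC[C@]12C | intermediate
17 | C10-methylidene allylic alcohol (C1 β-OH; C2 α-OTBS; C5=C6 silyl enol ether; cis-fused) | C=C1[C@@H](O)[C@H](O[Si](C)(C)C(C)(C)C)C[C@@H]2C=C(O[Si](C)(C)C(C)(C)C)CC[C@]12C | intermediate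
18 | C10-methylidene enone (C4=C5, C6=O; C1 β-OH; C2 α-OTBS) | C=C1[C@@H](O)[C@H](O[Si](C)(C)C(C)(C)C)CC2=CC(=O)CC[C@]12C | intermediate
19 | C10 β-methyl enone alcohol (C1 β-OH; C2 α-OTBS) | C[C@H]1[C@@H](O)[C@H](O[Si](C)(C)C(C)(C)C)CC2=CC(=O)CC[C@]12C | intermediate
20 | (S)-2-methylbutan-1-ol | CC[C@H](C)CO | starting material
21 | (S)-2-methylbutanal (not isolated) | CC[C@H](C)C=O | intermediate
22 | ethyl (2E,4E,6S)-6-methylocta-2,4-dienoate | CC[C@H](C)/C=C/C=C/C(=O)OCC | intermediate
23 | (2E,4E,6S)-6-methylocta-2,4-dienoic acid | CC[C@H](C)/C=C/C=C/C(=O)O | intermediate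
24 | mixed anhydride of 23 with 2,4,6-trichlorobenzoic acid (not isolated) | CC[C@H](C)/C=C/C=C/C(=O)OC(=O)c1c(Cl)cc(Cl)cc1Cl | intermediate
25 | C1 dienoate ester (C2 α-OTBS; C4=C5–C6=O enone) | CC[C@H](C)/C=C/C=C/C(=O)O[C@H]1[C@H](O[Si](C)(C)C(C)(C)C)CC2=CC(=O)CC[C@]2(C)[C@H]1C | intermediate
26 | lithium C6,C7-dienolate of 25 (not isolated) | CC[C@H](C)/C=C/C=C/C(=O)O[C@H]1[C@H](O[Si](C)(C)C(C)(C)C)CC2=CC(O[Li])=CC[C@]2(C)[C@H]1C | intermediate
27 | C7-hydroxy enone (C7 epimers) | CC[C@H](C)/C=C/C=C/C(=O)O[C@H]1[C@H](O[Si](C)(C)C(C)(C)C)CC2=CC(=O)C(O)C[C@]2(C)[C@H]1C | intermediate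
28 | C6,C7-dione (not isolated) | CC[C@H](C)/C=C/C=C/C(=O)O[C@H]1[C@H](O[Si](C)(C)C(C)(C)C)CC2=CC(=O)C(=O)C[C@]2(C)[C@H]1C | intermediate
29 | C2-O-TBS septeremophilane G | CC[C@H](C)/C=C/C=C/C(=O)O[C@H]1[C@H](O[Si](C)(C)C(C)(C)C)CC2=CC(=O)C(O)=C[C@]2(C)[C@H]1C | intermediate
30 | septeremophilane G | CC[C@H](C)/C=C/C=C/C(=O)O[C@H]1[C@H](O)CC2=CC(=O)C(O)=C[C@]2(C)[C@H]1C | target

**Step count**
Total: 18 steps. Longest linear sequence: 16 steps (steps 1–12 and 15–18); steps 13–14 make the side-chain acid.

**Steps most likely to fail**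

Step 5 (new method). The catalyst may select the enone face poorly, or acid-promoted loss of the silyl enol ether and stepwise Michael oligomerisation may outrun the cycloaddition. The fallback supplies the same bicycle by known chemistry and sets out from methyl vinyl ketone 3. Michael addition of 3 to 2-methylcyclohexane-1,3-dione F1 (water, 75 °C) gives 2-methyl-2-(3-oxobutyl)cyclohexane-1,3-dione F2. L-Proline-catalysed intramolecular aldol condensation (Hajos–Parrish–Eder–Sauer–Wiechert reaction, DMSO, rt) gives (S)-Wieland–Miescher ketone F3. Conjugate reduction with [(Ph3P)CuH]6 in the presence of TBSCl (benzene/THF, rt) reduces only the enone, delivers hydride to C4 on the face of the angular methyl and traps the enolate as the silyl enol ether, which returns to the route at 9. A trans-fused by-product would converge at step 11.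

Step 12. Ring A can flip between two half-chair forms, so hydrogen may reach both faces of the C10 methylene (poor facial selectivity), or the allylic hydroxyl may draw the catalyst to the β face. The fallback replaces steric control by a directing group and sets out from 18. Acylation of C1–OH with diethylphosphonoacetic acid (DCC, DMAP) gives the C1 diethylphosphonoacetate F4. HF·pyridine removes the C2 silyl group to give the C2 alcohol F5. Hydrogenation with [Ir(cod)(PCy3)(py)]PF6, which binds the α-oriented C2 hydroxyl and so delivers hydrogen to the α face of C10, gives the C10 β-methyl compound F6. Re-silylation (TBSOTf, 2,6-lutidine) gives the C2 silyl ether F7. Horner–Wadsworth–Emmons reaction (LiCl, i-Pr2NEt, MeCN) with (S,E)-4-methylhex-2-enal F8 (from aldehyde 21 and Ph3P=CHCHO) then builds the dienoate and returns to the route at 25, bypassing steps 12 and 15.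

Step 10. The titanium reagent may be consumed by the free hydroxyl or react too slowly at the crowded, α-oxygenated carbonyl, leading to incomplete conversion or enolisation. The fallback is a two-stage Peterson olefination from 16. Addition of Me3SiCH2Li/CeCl3 (an organocerium reagent of low basicity that adds to hindered, enolisable ketones; THF, −78 °C) gives the C10 β-hydroxysilane F9, and base-induced syn-elimination (KHMDS, THF, 0 °C) returns to the route at 17.

**Further compounds**
F1 | step 5 | 2-methylcyclohexane-1,3-dione | CC1C(=O)CCCC1=O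
F2 | step 5 | 2-methyl-2-(3-oxobutyl)cyclohexane-1,3-dione | CC(=O)CCC1(C)C(=O)CCCC1=O
F3 | step 5 | (S)-Wieland–Miescher ketone | O=C1CCCC2=CC(=O)CC[C@]12C
F4 | step 12 | C1 diethylphosphonoacetate of 18 | C=C1[C@@H](OC(=O)CP(=O)(OCC)OCC)[C@H](O[Si](C)(C)C(C)(C)C)CC2=CC(=O)CC[C@]12C
F5 | step 12 | C1 diethylphosphonoacetate with free C2 α-OH | C=C1[C@@H](OC(=O)CP(=O)(OCC)OCC)[C@H](O)CC2=CC(=O)CC[C@]12C
F6 | step 12 | C10 β-methyl C1 diethylphosphonoacetate with free C2 α-OH | C[C@H]1[C@@H](OC(=O)CP(=O)(OCC)OCC)[C@H](O)CC2=CC(=O)CC[C@]12C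
F7 | step 12 | C10 β-methyl C1 diethylphosphonoacetate C2 α-TBS ether | C[C@H]1[C@@H](OC(=O)CP(=O)(OCC)OCC)[C@H](O[Si](C)(C)C(C)(C)C)CC2=CC(=O)CC[C@]12C
F8 | step 12 | (S,E)-4-methylhex-2-enal | CC[C@H](C)/C=C/C=O
F9 | step 10 | C10 β-hydroxysilane from 16 (C10 epimers) | C[Si](C)(C)CC1(O)[C@@H](O)[C@H](O[Si](C)(C)C(C)(C)C)C[C@@H]2C=C(O[Si](C)(C)C(C)(C)C)CC[C@]12C
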